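Atoms are numbered in the order of the target SMILES. Everything rests on removing the enone carbon C2 from the seven-membered ring (C2, C3, C23, C26, C32, C33, C34). Because C34, C2 and C3 are contiguous, the C2-nor compound is a cis-fused hydrindanone in which ketone C34 sits next to C3, the carbon that carries the side chain. In one operation dibromocarbene adds to a regiodefined C34=C3 silyl enol ether and the adduct opens to the 2-bromocycloheptenone, creating C34–C2, C2–C3 and the tetrasubstituted enone; the bromide is then exchanged for the C1 methyl. The precursor is the per-triethylsilylated nor-skeleton, made by aldol union of a hydrindenone with an oxepane-fused cyclohexyl acetaldehyde.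

Key step: step 19

Remark: the facial sense of the Shi epoxidation of the tetrasubstituted enol acetate (step 2) is assumed to follow the spiro transition-state model that holds for trisubstituted alkenes; if it proved opposite, the enantiomeric ketone catalyst would be used.

Step 1
Reactants: 1 2-methylcyclopentanone
Product: 2 2-methylcyclopent-1-en-1-yl acetate
Conditions: Ac2O, HClO4 (cat.), CCl4, rt; distillation
Reagents that add atoms: acetic anhydride, CC(=O)OC(C)=O
Why: Acid-catalysed enol acetylation under equilibrating conditions should give the more substituted, tetrasubstituted enol ester, which is the regioisomer needed to oxidise the methyl-bearing carbon C29.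

Step 2
Reactants: 2 2-methylcyclopent-1-en-1-yl acetate
Product: 4 (R)-2-hydroxy-2-methylcyclopentanone, via epoxy acetate 3 (not isolated)
Conditions: D-fructose-derived Shi ketone (0.3 equiv), Oxone, K2CO3, Bu4NHSO4, MeCN/DMM/aq. buffer (pH 10.5), 0 °C; then K2CO3 (cat.), MeOH, 0 °C
Reagents that add atoms: potassium peroxymonosulfate (Oxone), [K+].[O-]S(=O)(=O)OO
Why: Shi asymmetric epoxidation of the enol ester by the chiral dioxirane should set C29 under catalyst control, and methanolysis of the epoxy acetate collapses to the α-hydroxy ketone with the C29–O bond retained.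

Step 3
Reactants: 4 (R)-2-hydroxy-2-methylcyclopentanone
Product: 5 (5R)-5-methyl-1,5-bis(triethylsilyloxy)cyclopent-1-ene
Conditions: TESOTf (2.3 equiv), Et3N, CH2Cl2, 0 °C
Reagents that add atoms: triethylsilyl trifluoromethanesulfonate, CC[Si](CC)(CC)OS(=O)(=O)C(F)(F)F
Why: Soft enolisation with a silyl triflate and an amine silylates the tertiary alcohol and forms the silyl enol ether in one operation, and the enol ether is regiodefined because only C26 carries α-hydrogens.

Step 4
Reactants: 5 (5R)-5-methyl-1,5-bis(triethylsilyloxy)cyclopent-1-ene; 6 mesityl oxide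
Product: 7 (2R,5S)-2-methyl-5-(2-methyl-4-oxopentan-2-yl)-2-(triethylsilyloxy)cyclopentan-1-one
Conditions: TiCl4 (1.1 equiv), CH2Cl2, −78 °C; aq. K2CO3
Reagents that add atoms: none
Why: Mukaiyama–Michael addition of the silyl enol ether to the titanium-activated β,β-disubstituted enone forms C26–C23 and the gem-dimethyl quaternary carbon, and the electrophile should approach C26 anti to the bulky C29 silyloxy group so that C23 ends up trans to that oxygen.

Step 5
Reactants: 7 (2R,5S)-2-methyl-5-(2-methyl-4-oxopentan-2-yl)-2-(triethylsilyloxy)cyclopentan-1-one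
Product: 9 (3R,7aS)-3-hydroxy-3,7,7-trimethyl-1,2,3,6,7,7a-hexahydro-5H-inden-5-one, via silyl ether enone 8 (not isolated)
Conditions: KOH (0.2 equiv), MeOH, 50 °C; then 1 M HCl, THF, rt; chromatography (removes any C26 epimer)
Reagents that add atoms: none
Why: Intramolecular aldol condensation of the methyl ketone (C33) onto the ring carbonyl (C32) closes the six-membered ring as the second half of a Robinson-type annulation, and mild acid then hydrolyses the silyl ether to free the C29 hydroxyl needed later as a directing group.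

Step 6
Reactants: 10 geranyl bromide; 11 N-methoxy-N-methylacetamide
Product: 12 (4E)-N-methoxy-N,5,9-trimethyldeca-4,8-dienamide
Conditions: LDA, THF, −78 °C (11); then 10, −78 → −40 °C
Reagents that add atoms: none
Why: SN2 alkylation of the amide lithium enolate with the allylic bromide forms C18–C19 and leaves the E-alkene untouched.

Step 7
Reactants: 12 (4E)-N-methoxy-N,5,9-trimethyldeca-4,8-dienamide
Product: 13 3-{(2R,3R)-3-[2-((2R)-3,3-dimethyloxiran-2-yl)ethyl]-3-methyloxiran-2-yl}-N-methoxy-N-methylpropanamide
Conditions: D-fructose-derived Shi ketone (0.6 equiv), Oxone, K2CO3, Bu4NHSO4, MeCN/DMM/aq. buffer (pH 10.5), 0 °C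
Reagents that add atoms: potassium peroxymonosulfate (Oxone), [K+].[O-]S(=O)(=O)OO
Why: Shi epoxidation of both electron-rich trisubstituted alkenes should give the R-configured epoxides by catalyst control, which fixes C11, C17 and (before its later inversion) C7.

Step 8
Reactants: 13 bis-epoxy Weinreb amide
Product: 14 5-{(2R,3R)-3-[2-((2R)-3,3-dimethyloxiran-2-yl)ethyl]-3-methyloxiran-2-yl}pent-1-en-3-one
Conditions: vinylMgBr, THF, −78 → 0 °C; inverse quench into cold aq. NH4Cl
Reagents that add atoms: vinylmagnesium bromide, C=C[Mg]Br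
Why: Weinreb ketone synthesis, in which the chelated tetrahedral adduct prevents over-addition, while the trisubstituted epoxides should be inert to the Grignard reagent at low temperature.

Step 9
Reactants: 14 bis-epoxy vinyl ketone
Product: 15 (Z)-trimethylsilyl enol ether, {[(3Z)-1-{(2R,3R)-3-[2-((2R)-3,3-dimethyloxiran-2-yl)ethyl]-3-methyloxiran-2-yl}hepta-3,6-dien-3-yl]oxy}trimethylsilane
Conditions: vinylMgBr, CuBr·SMe2 (10 mol%), TMSCl, THF, −78 °C; Et3N, pentane, filtration; used crude
Reagents that add atoms: vinylmagnesium bromide, C=C[Mg]Br; chlorotrimethylsilane, C[Si](C)(C)Cl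
Why: Copper-catalysed conjugate addition with in situ silylation traps the enolate regiospecifically as the C20=C6 enol ether carrying the allyl group, an isomer that direct enolisation of the corresponding ketone could not give selectively.

Step 10
Reactants: 15 (Z)-trimethylsilyl enol ether
Product: 17 (3R,5aR,6R,9aR)-3-hydroxy-2,2,5a-trimethyl-6-(prop-2-en-1-yl)octahydro-1-benzoxepin-7(2H)-one, via trimethylsilyl ether 16 (not isolated)
Conditions: TMSOTf (1.1 equiv), 2,6-di-tert-butyl-4-methylpyridine, CH2Cl2, −78 °C; then K2CO3 (cat.), MeOH, rt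
Reagents that add atoms: none
Why: Lewis-acid-triggered epoxide-opening cascade (tandem oxa-/carbacyclisation), in which the internal epoxide oxygen opens the silylated terminal epoxide at tertiary C13 and the enol ether carbon C6 opens the resulting epoxonium at tertiary C7 with inversion through a chair, giving the trans-fused oxepane–cyclohexanone with C11 and C17 inherited from the epoxides; the methanolic base removes the silyl ether and equilibrates C6 to the equatorial allyl epimer.

Step 11
Reactants: 17 hydroxy ketone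
Product: 18 (3R,5aR,6R,7S,9aR)-2,2,5a,7-tetramethyl-6-(prop-2-en-1-yl)decahydro-1-benzoxepine-3,7-diol
Conditions: MeLi, CeCl3 (3.5 equiv each), THF, −78 °C; aq. NH4Cl
Reagents that add atoms: methyllithium, [Li]C
Why: Organocerium 1,2-addition suppresses enolisation of the hindered ketone, and attack from the equatorial direction, anti to the axial C7 methyl, should place the new C20 hydroxyl axial and syn to that methyl.

Step 12
Reactants: 18 diol
Product: 19 bis(triethylsilyl) ether of 18
Conditions: TESOTf (3 equiv), 2,6-lutidine, CH2Cl2, 0 °C → rt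
Reagents that add atoms: triethylsilyl trifluoromethanesulfonate, CC[Si](CC)(CC)OS(=O)(=O)C(F)(F)F
Why: The silyl triflate is reactive enough to silylate both the neopentylic secondary and the axial tertiary hydroxyl, which prevents lactol formation once the aldehyde is unveiled.

Step 13
Reactants: 19 bis(triethylsilyl) ether
Product: 20 2-[(3R,5aR,6R,7S,9aR)-2,2,5a,7-tetramethyl-3,7-bis(triethylsilyloxy)decahydro-1-benzoxepin-6-yl]acetaldehyde
Conditions: O3, CH2Cl2, −78 °C; then PPh3, −78 °C → rt
Reagents that add atoms: ozone, [O-][O+]=O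
Why: Ozonolysis of the only alkene with reductive work-up cuts the allyl group down to the C5H2–C4HO unit.

Step 14
Reactants: 9 (3R,7aS)-hydroxy enone; 20 aldehyde
Product: 21 aldol adduct (β-hydroxy ketone joining C3 of 9 to carbinol carbon C4; C3/C4 epimers; other stereocentres as in 9 and 20)
Conditions: LDA (2.2 equiv), THF, −78 °C (9); then 20, −78 °C; aq. NH4Cl
Reagents that add atoms: none
Why: Kinetic deprotonation of the alkoxide of 9 gives the cross-conjugated α′-enolate at C3 (C33 is vinylic and blocked), and its aldol addition to the aldehyde forms C3–C4; the new stereocentres at C3 and C4 are uncontrolled and are erased in steps 15 and 18.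

Step 15
Reactants: 21 aldol adduct
Product: 23 cross-conjugated dienone with exocyclic C3=C4 (E/Z mixture, inconsequential), via C4 mesylate 22 (not isolated)
Conditions: MsCl, Et3N, CH2Cl2, 0 °C; then DBU, 0 °C
Reagents that add atoms: none
Why: The secondary aldol hydroxyl is sulfonylated much faster than the tertiary C29 hydroxyl, and E1cB elimination of the β-mesyloxy ketone gives the α-alkylidene ketone.

Step 16
Reactants: 23 dienone
Product: 24 cis-fused hexahydroindanone with the exocyclic C3=C4 enone retained and C29–OH free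
Conditions: [Ir(cod)(PCy3)(py)]PF6 (2–5 mol%), H2 (1 atm), CH2Cl2, 0 °C, monitored
Reagents that add atoms: none
Why: Hydroxyl-directed hydrogenation with Crabtree's catalyst, in which iridium bound to the allylic C29 hydroxyl delivers hydrogen to C32=C33 from the hydroxyl face and so sets C32–H cis to C26–H, while the undirected exocyclic alkene, shielded by the C23 gem-dimethyl group, should survive.

Step 17
Reactants: 24 hydroxy enone
Product: 25 C29 triethylsilyl ether of 24
Conditions: TESOTf (1.2 equiv), 2,6-lutidine, CH2Cl2, −78 → 0 °C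
Reagents that add atoms: triethylsilyl trifluoromethanesulfonate, CC[Si](CC)(CC)OS(=O)(=O)C(F)(F)F
Why: O-silylation of the alcohol is much faster than enolisation of the ketone at low temperature and masks the last hydroxyl before the carbene chemistry.

Step 18
Reactants: 25 tris(triethylsilyl) enone
Product: 26 C34=C3 triethylsilyl enol ether of the per-silylated C2-nor skeleton
Conditions: Et3SiH, RhCl(PPh3)3 (2 mol%), toluene, 50 °C
Reagents that add atoms: triethylsilane, CC[SiH](CC)CC
Why: Rhodium-catalysed 1,4-hydrosilylation of the s-cis α-alkylidene ketone delivers hydride to C4 and silicon to oxygen, so the tetrasubstituted enol ether is formed only between C34 and C3.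

Step 19
Reactants: 26 C34=C3 triethylsilyl enol ether; 27 bromoform
Product: 29 tris(triethylsilyl) 2-bromocyclohept-2-enone (bromine on C2), via dibromocyclopropane 28 (not isolated)
Conditions: CHBr3 (3 equiv), KOtBu (4 equiv), pentane, −20 → 0 °C; then toluene, 80 °C
Reagents that add atoms: none
Why: Dibromocarbene, formed by α-elimination from bromoform, adds in a concerted [2+1] step to the electron-rich C34=C3 enol ether; on warming the endo C–Br bond ionises while the C34–C3 bond opens in a disrotatory electrocyclic process, and the silyloxy-stabilised 2-bromoallyl cation gives up its silyl group to bromide to leave the ketone. The closest known reaction type is the ring expansion of cyclic silyl enol ethers through dihalocarbene adducts to 2-halocycloalk-2-enones. The seven-membered ring is not closed by cyclisation: it grows from the six-membered ring by insertion of C2, through three-membered-ring formation followed by opening of the shared bond. No stereocentre is created in the product, since the two cyclopropane stereocentres are transient and C26 and C32 are not touched. The step needs only regio- and chemoselectivity, which are secured by the enol ether position fixed in step 18, by the absence of any other alkene, and by the triethylsilyl enol ether, which resists tert-butoxide better than a trimethylsilyl one.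

Step 20
Reactants: 29 bromoenone
Product: 30 tris(triethylsilyl) ether of the target
Conditions: MeB(OH)2, Pd(OAc)2 (5 mol%), SPhos (10 mol%), K3PO4, toluene/H2O, 90 °C
Reagents that add atoms: methylboronic acid, CB(O)O
Why: Suzuki–Miyaura coupling of the electron-poor α-bromo enone, for which oxidative addition is easy and a bulky biarylphosphine should cope with the tetrasubstituted alkene, installs the C1 methyl.

Step 21
Reactants: 30 tris(triethylsilyl) ether
Product: 31 target CNP0397160.1
Conditions: HF·pyridine, THF/pyridine, 0 °C → rt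
Reagents that add atoms: none
Why: Fluoride-driven cleavage of the three silyl ethers under buffered conditions should leave the enone and the tertiary alcohols intact.

Compound list
1 | 2-methylcyclopentanone (racemic) | CC1CCCC1=O | starting material
2 | 2-methylcyclopent-1-en-1-yl acetate | CC(=O)OC1=C(C)CCC1 | intermediate
3 | (1R,5R)-5-methyl-6-oxabicyclo[3.1.0]hexan-1-yl acetate | C[C@@]12CCC[C@]1(OC(C)=O)O2 | intermediate (not isolated)
4 | (R)-2-hydroxy-2-methylcyclopentanone | C[C@@]1(O)CCCC1=O | intermediate
5 | (5R)-5-methyl-1,5-bis(triethylsilyloxy)cyclopent-1-ene | C[C@@]1(O[Si](CC)(CC)CC)CCC=C1O[Si](CC)(CC)CC | intermediate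
6 | mesityl oxide (4-methylpent-3-en-2-one) | CC(C)=CC(C)=O | starting material
7 | (2R,5S)-2-methyl-5-(2-methyl-4-oxopentan-2-yl)-2-(triethylsilyloxy)cyclopentan-1-one | C[C@@]1(O[Si](CC)(CC)CC)CC[C@@H](C(C)(C)CC(C)=O)C1=O | intermediate
8 | (3R,7aS)-3,7,7-trimethyl-3-(triethylsilyloxy)-1,2,3,6,7,7a-hexahydro-5H-inden-5-one | O=C1CC(C)(C)[C@@H]2CC[C@@](C)(O[Si](CC)(CC)CC)C2=C1 | intermediate (not isolated)
9 | (3R,7aS)-3-hydroxy-3,7,7-trimethyl-1,2,3,6,7,7a-hexahydro-5H-inden-5-one (C26–H cis to C29–OH) | O=C1CC(C)(C)[C@@H]2CC[C@@](C)(O)C2=C1 | intermediate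
10 | geranyl bromide | CC(C)=CCC/C(C)=C/CBr | starting material
11 | N-methoxy-N-methylacetamide | CC(=O)N(C)OC | starting material
12 | (4E)-N-methoxy-N,5,9-trimethyldeca-4,8-dienamide | CC(C)=CCC/C(C)=C/CCC(=O)N(C)OC | intermediate
13 | 3-{(2R,3R)-3-[2-((2R)-3,3-dimethyloxiran-2-yl)ethyl]-3-methyloxiran-2-yl}-N-methoxy-N-methylpropanamide | CC1(C)O[C@@H]1CC[C@@]2(C)O[C@@H]2CCC(=O)N(C)OC | intermediate
14 | 5-{(2R,3R)-3-[2-((2R)-3,3-dimethyloxiran-2-yl)ethyl]-3-methyloxiran-2-yl}pent-1-en-3-one | CC1(C)O[C@@H]1CC[C@@]2(C)O[C@@H]2CCC(=O)C=C | intermediate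
15 | (Z)-trimethylsilyl enol ether of the bis-epoxy hepta-3,6-dien-3-ol | CC1(C)O[C@@H]1CC[C@@]2(C)O[C@@H]2CC/C(O[Si](C)(C)C)=C/CC=C | intermediate
16 | (3R,5aR,6R,9aR)-2,2,5a-trimethyl-6-(prop-2-en-1-yl)-3-(trimethylsilyloxy)octahydro-1-benzoxepin-7(2H)-one | C=CC[C@@H]1[C@@]2(C)CC[C@@H](O[Si](C)(C)C)C(C)(C)O[C@@H]2CCC1=O | intermediate (not isolated)
17 | (3R,5aR,6R,9aR)-3-hydroxy-2,2,5a-trimethyl-6-(prop-2-en-1-yl)octahydro-1-benzoxepin-7(2H)-one (trans-fused, allyl equatorial) | C=CC[C@@H]1[C@@]2(C)CC[C@@H](O)C(C)(C)O[C@@H]2CCC1=O | intermediate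
18 | (3R,5aR,6R,7S,9aR)-2,2,5a,7-tetramethyl-6-(prop-2-en-1-yl)decahydro-1-benzoxepine-3,7-diol (C20–OH axial, syn to the angular methyl) | C=CC[C@@H]1[C@@]2(C)CC[C@@H](O)C(C)(C)O[C@@H]2CC[C@]1(C)O | intermediate
19 | bis(triethylsilyl) ether of 18 | C=CC[C@@H]1[C@@]2(C)CC[C@@H](O[Si](CC)(CC)CC)C(C)(C)O[C@@H]2CC[C@]1(C)O[Si](CC)(CC)CC | intermediate
20 | 2-[(3R,5aR,6R,7S,9aR)-2,2,5a,7-tetramethyl-3,7-bis(triethylsilyloxy)decahydro-1-benzoxepin-6-yl]acetaldehyde | O=CC[C@@H]1[C@@]2(C)CC[C@@H](O[Si](CC)(CC)CC)C(C)(C)O[C@@H]2CC[C@]1(C)O[Si](CC)(CC)CC | intermediate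
21 | aldol adduct: enone 9 bonded at C3 to the carbinol carbon C4 of the right half (C3/C4 epimers) | O=C1C(C(O)C[C@@H]2[C@@]3(C)CC[C@@H](O[Si](CC)(CC)CC)C(C)(C)O[C@@H]3CC[C@]2(C)O[Si](CC)(CC)CC)C(C)(C)[C@@H]2CC[C@@](C)(O)C2=C1 | intermediate
22 | C4 methanesulfonate of 21 | O=C1C(C(OS(C)(=O)=O)C[C@@H]2[C@@]3(C)CC[C@@H](O[Si](CC)(CC)CC)C(C)(C)O[C@@H]3CC[C@]2(C)O[Si](CC)(CC)CC)C(C)(C)[C@@H]2CC[C@@](C)(O)C2=C1 | intermediate (not isolated)
23 | cross-conjugated dienone: ring C33=C32 enone plus exocyclic C3=C4 alkylidene (E/Z mixture) | O=C1C(=CC[C@@H]2[C@@]3(C)CC[C@@H](O[Si](CC)(CC)CC)C(C)(C)O[C@@H]3CC[C@]2(C)O[Si](CC)(CC)CC)C(C)(C)[C@@H]2CC[C@@](C)(O)C2=C1 | intermediate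
24 | cis-fused hydrindanone with exocyclic C3=C4 enone; H26, H32 and the C29 hydroxyl on one face | O=C1C(=CC[C@@H]2[C@@]3(C)CC[C@@H](O[Si](CC)(CC)CC)C(C)(C)O[C@@H]3CC[C@]2(C)O[Si](CC)(CC)CC)C(C)(C)[C@@H]2CC[C@@](C)(O)[C@@H]2C1 | intermediate
25 | C29 triethylsilyl ether of 24 | O=C1C(=CC[C@@H]2[C@@]3(C)CC[C@@H](O[Si](CC)(CC)CC)C(C)(C)O[C@@H]3CC[C@]2(C)O[Si](CC)(CC)CC)C(C)(C)[C@@H]2CC[C@@](C)(O[Si](CC)(CC)CC)[C@@H]2C1 | intermediate
26 | per-triethylsilylated C2-nor skeleton as its C34=C3 silyl enol ether | CC[Si](CC)(CC)OC1=C(CC[C@@H]2[C@@]3(C)CC[C@@H](O[Si](CC)(CC)CC)C(C)(C)O[C@@H]3CC[C@]2(C)O[Si](CC)(CC)CC)C(C)(C)[C@@H]2CC[C@@](C)(O[Si](CC)(CC)CC)[C@@H]2C1 | intermediate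
27 | bromoform | BrC(Br)Br | starting material
28 | dibromocyclopropane adduct (CBr2 bridging C34 and C3; the two new ring stereocentres undefined) | CC[Si](CC)(CC)OC15C(CC[C@@H]2[C@@]3(C)CC[C@@H](O[Si](CC)(CC)CC)C(C)(C)O[C@@H]3CC[C@]2(C)O[Si](CC)(CC)CC)(C5(Br)Br)C(C)(C)[C@@H]2CC[C@@](C)(O[Si](CC)(CC)CC)[C@@H]2C1 | intermediate (not isolated)
29 | tris(triethylsilyl) 2-bromocyclohept-2-enone (target skeleton with Br in place of the C1 methyl) | BrC1=C(CC[C@@H]2[C@@]3(C)CC[C@@H](O[Si](CC)(CC)CC)C(C)(C)O[C@@H]3CC[C@]2(C)O[Si](CC)(CC)CC)C(C)(C)[C@@H]2CC[C@@](C)(O[Si](CC)(CC)CC)[C@@H]2CC1=O | intermediate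
30 | tris(triethylsilyl) ether of the target | CC1=C(CC[C@@H]2[C@@]3(C)CC[C@@H](O[Si](CC)(CC)CC)C(C)(C)O[C@@H]3CC[C@]2(C)O[Si](CC)(CC)CC)C(C)(C)[C@@H]2CC[C@@](C)(O[Si](CC)(CC)CC)[C@@H]2CC1=O | intermediate
31 | CNP0397160.1 | CC1=C(CC[C@@H]2[C@@]3(C)CC[C@@H](O)C(C)(C)O[C@@H]3CC[C@]2(C)O)C(C)(C)[C@@H]2CC[C@@](C)(O)[C@@H]2CC1=O | target

Total step count: 21. Longest linear sequence: 16 steps (steps 6–13, then 14–21).

Steps most likely to fail

Step 19. The carbene may add only slowly to the tetrasubstituted enol ether shielded by the C23 gem-dimethyl group, tert-butoxide may desilylate the enol ether before cyclopropanation, or the adduct may resist ring opening. The fallback sets out from 26 and returns at 30, so that steps 19 and 20 are replaced. Ethylidene transfer with diethylzinc and 1,1-diiodoethane (Furukawa-type Simmons–Smith reaction) would give the methyl-substituted silyloxycyclopropane F1. Oxidation with FeCl3 in DMF (Ito–Saegusa ring expansion) would cleave the C34–C3 bond through the tertiary C3 radical to the ring-expanded β-chloro ketone F2. Sodium acetate in methanol would then eliminate hydrogen chloride to give 30, with the C1 methyl already in place. Any silyl ether lost to the iron salt is harmless because step 21 removes them all.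

Step 4. Facial selectivity at C26 may be poor, since the controlling centre C29 carries two groups of similar size, and C26 may also epimerise during the basic ring closure. The fallback sets out from 9 taken as a mixture of C26 epimers and returns at 9 as a single diastereomer. Potassium tert-butoxide followed by kinetic protonation with acetic acid would move the alkene out of conjugation to give the β,γ-unsaturated ketone F3, in which C26 is no longer a stereocentre. Hydrogenation with Crabtree's catalyst, directed by the allylic C29 hydroxyl, would deliver both ring-fusion hydrogens to the tetrasubstituted C26=C32 alkene from the hydroxyl face and give the cis-hydrindanone F4. Dehydrogenation with IBX can only take place towards C33–C32, because C23 is quaternary, and would return 9 with C26 fixed by the C29 centre.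

Step 16. Site-selectivity may be lost, with the exocyclic C3=C4 alkene reduced alongside or instead of the ring alkene, which would destroy the handle for the regiodefined enol ether. The fallback sets out from 21 and returns at 24. The aldol adduct, which has only one C=C bond, would be hydrogenated under the same hydroxyl-directed conditions to the saturated β-hydroxy ketone F5. Selective mesylation of the secondary hydroxyl would give the mesylate F6, and elimination with DBU would then form the exocyclic enone 24.

Further compounds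
F1 | step 19 | methyl-substituted silyloxycyclopropane (CH(CH3) bridging C34 and C3 of 26) | CC[Si](CC)(CC)OC15C(CC[C@@H]2[C@@]3(C)CC[C@@H](O[Si](CC)(CC)CC)C(C)(C)O[C@@H]3CC[C@]2(C)O[Si](CC)(CC)CC)(C5C)C(C)(C)[C@@H]2CC[C@@](C)(O[Si](CC)(CC)CC)[C@@H]2C1
F2 | step 19 | ring-expanded β-chloro ketone (Cl on C3, methyl on C2) | CC1C(Cl)(CC[C@@H]2[C@@]3(C)CC[C@@H](O[Si](CC)(CC)CC)C(C)(C)O[C@@H]3CC[C@]2(C)O[Si](CC)(CC)CC)C(C)(C)[C@@H]2CC[C@@](C)(O[Si](CC)(CC)CC)[C@@H]2CC1=O
F3 | step 4 | (3R)-3-hydroxy-3,7,7-trimethyl-1,2,3,4,6,7-hexahydro-5H-inden-5-one | O=C1CC(C)(C)C2=C(C1)[C@](C)(O)CC2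
F4 | step 4 | (3R,3aR,7aR)-3-hydroxy-3,7,7-trimethyloctahydro-5H-inden-5-one | O=C1CC(C)(C)[C@@H]2CC[C@@](C)(O)[C@@H]2C1
F5 | step 16 | ring-saturated aldol adduct (cis-fused, C3/C4 epimers) | O=C1C(C(O)C[C@@H]2[C@@]3(C)CC[C@@H](O[Si](CC)(CC)CC)C(C)(C)O[C@@H]3CC[C@]2(C)O[Si](CC)(CC)CC)C(C)(C)[C@@H]2CC[C@@](C)(O)[C@@H]2C1
F6 | step 16 | C4 methanesulfonate of F5 | O=C1C(C(OS(C)(=O)=O)C[C@@H]2[C@@]3(C)CC[C@@H](O[Si](CC)(CC)CC)C(C)(C)O[C@@H]3CC[C@]2(C)O[Si](CC)(CC)CC)C(C)(C)[C@@H]2CC[C@@](C)(O)[C@@H]2C1
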